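**Assumptions (one line each):**
- 4-Bromo-2,6-dimethoxyphenol, (S)-TBDPS glycidyl ether and 4-fluoro-3-hydroxybenzaldehyde are commercial.
- The target is the trans-(2R,3R) benzodioxane, with the styryl group para to the oxygen on C3, as read from the SMILES.

## Retrosynthetic overview
1. The (E)-stilbene is made last by Horner–Wadsworth–Emmons (HWE) olefination of a benzodioxane-7-carbaldehyde with a bis-silyl-protected 3,5-dihydroxybenzylphosphonate.
2. The only ring to be formed is the trans-2,3-disubstituted 1,4-benzodioxane. It comes from a new DDQ-triggered p-quinone-methide (QM) 6-exo oxa-cyclization of a syringyl CH2 onto an ortho phenol. C3 is already set, and C2 is set relative to it.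
3. The C3–O4 aryl ether is made by SNAr of a secondary alkoxide onto a fluoroarene activated by the para CHO. This proceeds with retention at carbon and also supplies the handle for the stilbene.
4. The C3 stereocentre comes from (S)-TBDPS glycidyl ether, opened by the syringyl Grignard with Cu catalysis.

## Route

**Step 1**
Reactants: 1 (4-bromo-2,6-dimethoxyphenol); 2 (allyl bromide)
Product: 3 (2-(allyloxy)-5-bromo-1,3-dimethoxybenzene)
Conditions: K2CO3, acetone, reflux
Reagents that add atoms: allyl bromide, C=CCBr
Why: Williamson O-allylation masks the syringyl OH so the Grignard and SNAr steps can run. Allyl is removable under neutral Pd(0) conditions later. No stereocentre is involved.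

**Step 2**
Reactants: 3; 4 ((S)-tert-butyldiphenylsilyl glycidyl ether)
Product: 5 ((S)-1-[4-(allyloxy)-3,5-dimethoxyphenyl]-3-(TBDPSO)propan-2-ol)
Conditions: (i) Mg, I2 (cat.), THF, reflux, to form ArMgBr from 3; (ii) 4, CuI (10 mol%), THF, –20 → 0 °C; then aq. NH4Cl
Reagents that add atoms: none
Why: Cu-catalysed Grignard opening of a terminal epoxide occurs at the CH2 and does not touch the stereocentre, so the (S) centre of 4 becomes the (S) carbinol 5 (same CIP priority order).

**Step 3**
Reactants: 6 (4-fluoro-3-hydroxybenzaldehyde); 2 (allyl bromide)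
Product: 7 (3-(allyloxy)-4-fluorobenzaldehyde)
Conditions: K2CO3, DMF, rt
Reagents that add atoms: allyl bromide, C=CCBr
Why: Williamson O-allylation of the phenol protects the future O1 oxygen as an allyl ether that can be removed with the syringyl allyl ether in Step 5.

**Step 4**
Reactants: 5; 7
Product: 8 (SNAr aryl ether: (S)-1-[4-(allyloxy)-3,5-dimethoxyphenyl]-3-(TBDPSO)propan-2-yl 2-(allyloxy)-4-formylphenyl ether)
Conditions: NaH (1.3 equiv), DMF, 0 °C → rt, 5 + 7 (1.1 equiv)
Reagents that add atoms: none
Why: Nucleophilic aromatic substitution (SNAr) of F, which is para to CHO, by the secondary alkoxide. The C–O bond at the carbinol carbon is never broken, so its configuration is retained; it is still S for these substituents.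

**Step 5**
Reactants: 8
Product: 9 (diphenol: 4-hydroxy-3,5-dimethoxyphenyl / 2-hydroxy-4-formylphenyl ether, (S)-configured)
Conditions: Pd(PPh3)4 (5 mol%), K2CO3, MeOH, rt
Reagents that add atoms: none
Why: Pd(0) Tsuji–Trost O-deallylation of both aryl allyl ethers is neutral and leaves CHO, the silyl ether and the aryl alkyl ether untouched.

**Step 6**
Reactants: 9
Product: 10 ((2R,3R)-trans-2-(4-hydroxy-3,5-dimethoxyphenyl)-3-[(TBDPSO)methyl]-benzodioxane-7-carbaldehyde; numbering has the aryl-bearing carbon as C2, so CHO is para to O4)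
Conditions: DDQ (1.1 equiv), CH2Cl2 (0.02 M), 4 Å MS, 0 °C → rt, 3 h; then aq. NaHCO3
Reagents that add atoms: none
Why: **Proposed new method:** DDQ abstracts hydride from the benzylic CH2 of the free 4-alkylsyringol (a very electron-rich phenol) to give a p-quinone methide. The other phenol sits on an aldehyde-bearing, electron-poor ring and is not oxidised, so the oxidation is chemoselective. The tethered phenol then adds to the QM carbon (Cα) in a 6-exo fashion. The chair-like transition state places CH2OTBDPS pseudo-equatorial, so the aryl and CH2OR groups end up trans. Trans is also the thermodynamic isomer, and acidic DDQH2 can reopen a cis isomer through the QM. The existing (S)/(R) C3 centre fixes which QM face is attacked, giving (2R,3R). The closest known chemistry is DDQ or Ag2O oxidation of 4-alkylphenols to p-QMs with intramolecular trapping (chromans, dihydrobenzofurans), and the biomimetic trapping of QMs by catechol OH in benzodioxane lignin formation. It has not been shown for forming a 2-aryl-3-substituted 1,4-benzodioxane from a CH2 precursor.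

**Step 7**
Reactants: 11 (methyl 3,5-dihydroxybenzoate); 12 (TBSCl)
Product: 13 (methyl 3,5-bis(TBSO)benzoate)
Conditions: imidazole, DMF, rt
Reagents that add atoms: TBSCl, CC(C)(C)[Si](C)(C)Cl
Why: Standard silylation of phenols; the TBS groups will survive HWE basic conditions and be removed with fluoride at the end.

**Step 8**
Reactants: 13
Product: 14 (3,5-bis(TBSO)benzyl alcohol)
Conditions: DIBAL-H (3 equiv), CH2Cl2, –78 → 0 °C
Reagents that add atoms: none
Why: DIBAL-H reduces the ester to the primary alcohol; aryl silyl ethers tolerate it at low temperature.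

**Step 9**
Reactants: 14; 15 (CBr4)
Product: 16 (3,5-bis(TBSO)benzyl bromide)
Conditions: PPh3, CH2Cl2, 0 °C, 1 h
Reagents that add atoms: carbon tetrabromide, BrC(Br)(Br)Br
Why: Appel bromination is neutral, so the acid-labile silyl aryl ethers survive; the bromide is used crude.

**Step 10**
Reactants: 16; 17 (P(OEt)3)
Product: 18 (diethyl 3,5-bis(TBSO)benzylphosphonate)
Conditions: neat, 130 °C, 3 h, with EtBr distilled off
Reagents that add atoms: triethyl phosphite, CCOP(OCC)OCC
Why: Michaelis–Arbuzov reaction converts the benzylic bromide into the phosphonate.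

**Step 11**
Reactants: 10; 18
Product: 19 (protected (E)-stilbene)
Conditions: NaH (3.5 equiv), THF, 0 °C → rt, 12 h
Reagents that add atoms: none
Why: The HWE reaction of an aryl aldehyde with a benzylphosphonate gives the (E)-stilbene selectively. Excess base covers the free syringyl phenol, and the C2 and C3 stereocentres have no acidic H and are untouched.

**Step 12**
Reactants: 19
Product: 20 (target)
Conditions: TBAF (5 equiv), AcOH (5 equiv), THF, 0 °C → rt, 8 h
Reagents that add atoms: none
Why: Fluoride removes the two aryl TBS groups and the primary TBDPS group. Buffering with AcOH prevents phenoxide-driven QM cleavage of the benzylic aryl ether, and the stereocentres are unaffected.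

## Compound list
1 | 4-bromo-2,6-dimethoxyphenol | COc1cc(Br)cc(OC)c1O | starting material
2 | allyl bromide | C=CCBr | starting material
3 | 2-(allyloxy)-5-bromo-1,3-dimethoxybenzene | C=CCOc1c(OC)cc(Br)cc1OC | intermediate
4 | (S)-tert-butyldiphenylsilyl glycidyl ether | CC(C)(C)[Si](c1ccccc1)(c1ccccc1)OC[C@@H]1CO1 | starting material
5 | (S)-1-[4-(allyloxy)-3,5-dimethoxyphenyl]-3-(TBDPSO)propan-2-ol | C=CCOc1c(OC)cc(C[C@H](O)CO[Si](c2ccccc2)(c2ccccc2)C(C)(C)C)cc1OC | intermediate
6 | 4-fluoro-3-hydroxybenzaldehyde | O=Cc1ccc(F)c(O)c1 | starting material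
7 | 3-(allyloxy)-4-fluorobenzaldehyde | C=CCOc1cc(C=O)ccc1F | intermediate
8 | SNAr aryl ether (S) | C=CCOc1c(OC)cc(C[C@H](Oc2ccc(C=O)cc2OCC=C)CO[Si](c2ccccc2)(c2ccccc2)C(C)(C)C)cc1OC | intermediate
9 | diphenol (S) | COc1cc(C[C@H](Oc2ccc(C=O)cc2O)CO[Si](c2ccccc2)(c2ccccc2)C(C)(C)C)cc(OC)c1O | intermediate
10 | (2R,3R)-trans-benzodioxane aldehyde | COc1cc([C@H]2Oc3cc(C=O)ccc3O[C@@H]2CO[Si](c2ccccc2)(c2ccccc2)C(C)(C)C)cc(OC)c1O | intermediate
11 | methyl 3,5-dihydroxybenzoate | COC(=O)c1cc(O)cc(O)c1 | starting material
12 | TBSCl | CC(C)(C)[Si](C)(C)Cl | starting material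
13 | methyl 3,5-bis(TBSO)benzoate | COC(=O)c1cc(O[Si](C)(C)C(C)(C)C)cc(O[Si](C)(C)C(C)(C)C)c1 | intermediate
14 | 3,5-bis(TBSO)benzyl alcohol | OCc1cc(O[Si](C)(C)C(C)(C)C)cc(O[Si](C)(C)C(C)(C)C)c1 | intermediate
15 | carbon tetrabromide | BrC(Br)(Br)Br | starting material
16 | 3,5-bis(TBSO)benzyl bromide | BrCc1cc(O[Si](C)(C)C(C)(C)C)cc(O[Si](C)(C)C(C)(C)C)c1 | intermediate
17 | triethyl phosphite | CCOP(OCC)OCC | starting material
18 | diethyl 3,5-bis(TBSO)benzylphosphonate | CCOP(=O)(OCC)Cc1cc(O[Si](C)(C)C(C)(C)C)cc(O[Si](C)(C)C(C)(C)C)c1 | intermediate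
19 | protected (E)-stilbene | COc1cc([C@H]2Oc3cc(/C=C/c4cc(O[Si](C)(C)C(C)(C)C)cc(O[Si](C)(C)C(C)(C)C)c4)ccc3O[C@@H]2CO[Si](c2ccccc2)(c2ccccc2)C(C)(C)C)cc(OC)c1O | intermediate
20 | target | COc1cc([C@H]2Oc3cc(/C=C/c4cc(O)cc(O)c4)ccc3O[C@@H]2CO)cc(OC)c1O | target

## Totals
- Total steps: 12, of which 4 are the phosphonate branch (Steps 7–10).
- Longest linear sequence: 7 steps (Steps 1, 2, 4, 5, 6, 11, 12).

## Three steps most likely to fail
1. **Step 6 (proposed new DDQ/QM cyclization).**
   - Risks: the QM may lose Cβ–H to give an achiral enol ether, which erodes the C3 stereocentre; the product may be over-oxidised; cis/trans selectivity may be poor.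
   - Fallback (known chemistry, different approach): Sharpless AE of (E)-4-O-allylsinapyl alcohol with L-(+)-DET gives the (2S,3S)-epoxy alcohol. After TBDPS protection, open the epoxide at the benzylic carbon with the phenoxide of 4-TBSO-3-hydroxybenzaldehyde (inversion). Remove the TBS with TBAF and close the ring by intramolecular Mitsunobu (inversion at Cβ). The double inversion gives the trans-(2R,3R) benzodioxane directly.
2. **Step 4 (SNAr of the hindered secondary alkoxide).**
   - Risks: TBDPS 1,2-migration, aldehyde side reactions, incomplete conversion.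
   - Fallback: Pd-catalysed C–O coupling (Pd/biarylphosphine, Cs2CO3, toluene) of alcohol 5 with 4-bromo-3-(allyloxy)benzaldehyde, which also goes with retention at carbon.
3. **Step 11 (HWE on a free-phenol aldehyde with aryl TBS groups).**
   - Risks: partial desilylation or low conversion under excess NaH.
   - Fallback: Julia–Kocienski olefination of the aldehyde with the 3,5-bis(TBSO)benzyl 1-phenyltetrazolyl sulfone (KHMDS, THF, –78 °C). This is a different bond-forming reaction and is also E-selective.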